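**Retrosynthetic overview**
- The target 26 comes from macrocyclic stilbene 25 by one hydrogenation that saturates the last C=C and removes both benzyl ethers.
- The 18-membered ring, the only ring formed in the route (the four benzene rings are bought), closes by intramolecular Wittig macrocyclisation of formyl phosphonium salt 23 across the ring B–ring C bridge.
- 23 comes from bibenzyl 20, made by intermolecular Wittig union of the A–B aldehyde 10 with the C–D phosphonium salt 17 (ring D–ring A bridge), then benzyl-sparing alkene reduction.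
- 10 comes from SNAr of fluoro-aldehyde 7 (3-fluoro-4-methoxyphenol, directed ortho-metalation/formylation, MOM-to-Bn swap) with acetal phenol 9.
- 17 comes from SNAr of methyl 4-(benzyloxy)-3-hydroxybenzoate 12 with 4-fluorobenzaldehyde 13, then reduction, bromination and PPh3.

Assumption: the target SMILES has no stereodescriptor and no stereogenic centre, so it is treated as achiral (macrocycle ring flips taken as fast) and no enantioselective step is needed.

**Step 1**
Reactants: 1 3-fluoro-4-methoxyphenol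
Product: 2 2-fluoro-1-methoxy-4-(methoxymethoxy)benzene
Conditions: NaH, MOMCl, THF/DMF, 0 °C to rt
Reagents that add atoms: chloromethyl methyl ether COCCl
Why: Williamson-type O-alkylation of the sodium phenoxide installs a MOM ether that is a strong ortho-metalation director.

**Step 2**
Reactants: 2 2-fluoro-1-methoxy-4-(methoxymethoxy)benzene
Product: 5 2-fluoro-3-methoxy-6-(methoxymethoxy)benzaldehyde, via aryllithium 3 (not isolated), via lithium hemiaminal alkoxide 4 (not isolated)
Conditions: n-BuLi, THF, −78 °C; DMF, −78 °C; then H2O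
Reagents that add atoms: N,N-dimethylformamide CN(C)C=O
Why: Directed ortho-metalation removes the C–H flanked by F and OMOM (the most acidic site, kept at −78 °C to avoid LiF loss to a benzyne) and DMF formylates the aryllithium.

**Step 3**
Reactants: 5 2-fluoro-3-methoxy-6-(methoxymethoxy)benzaldehyde
Product: 6 2-fluoro-6-hydroxy-3-methoxybenzaldehyde
Conditions: 3 M aq. HCl, THF, 50 °C
Reagents that add atoms: none
Why: Acid-catalysed acetal hydrolysis cleaves the MOM ether, leaving the aryl fluoride, methyl ether and aldehyde untouched.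

**Step 4**
Reactants: 6 2-fluoro-6-hydroxy-3-methoxybenzaldehyde
Product: 7 6-(benzyloxy)-2-fluoro-3-methoxybenzaldehyde
Conditions: BnBr, K2CO3, DMF, 50 °C
Reagents that add atoms: benzyl bromide BrCc1ccccc1
Why: Williamson etherification of the salicylaldehyde-type phenol is much faster at 50 °C than any SNAr at the fluoride, and gives a phenol protection that falls in the final hydrogenation.

**Step 5**
Reactants: 8 3-hydroxybenzaldehyde
Product: 9 3-(1,3-dioxolan-2-yl)phenol
Conditions: ethylene glycol, p-TsOH (cat.), toluene, Dean–Stark, reflux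
Reagents that add atoms: ethylene glycol OCCO
Why: Acid-catalysed acetalisation with azeotropic water removal masks the aldehyde while leaving the phenol free for ether formation.

**Step 6**
Reactants: 7 6-(benzyloxy)-2-fluoro-3-methoxybenzaldehyde; 9 3-(1,3-dioxolan-2-yl)phenol
Product: 10 6-(benzyloxy)-2-[3-(1,3-dioxolan-2-yl)phenoxy]-3-methoxybenzaldehyde
Conditions: K2CO3, DMF, 120 °C
Reagents that add atoms: none
Why: SNAr of the phenoxide at the fluoride activated by the ortho formyl group forms the ring A–ring B diaryl ether; the acetal and benzyl ether are stable to base.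

**Step 7**
Reactants: 11 methyl 3,4-dihydroxybenzoate
Product: 12 methyl 4-(benzyloxy)-3-hydroxybenzoate
Conditions: BnBr (1.0 equiv), K2CO3 (1.1 equiv), DMF, rt; chromatography
Reagents that add atoms: benzyl bromide BrCc1ccccc1
Why: Williamson mono-alkylation goes mainly at the 4-OH, which is the more acidic phenol because it is conjugated with the para ester.

**Step 8**
Reactants: 12 methyl 4-(benzyloxy)-3-hydroxybenzoate; 13 4-fluorobenzaldehyde
Product: 14 methyl 4-(benzyloxy)-3-(4-formylphenoxy)benzoate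
Conditions: K2CO3, DMF, 130 °C
Reagents that add atoms: none
Why: SNAr at the para-formyl-activated fluoride forms the ring C–ring D diaryl ether with ester and aldehyde already differentiated.

**Step 9**
Reactants: 14 methyl 4-(benzyloxy)-3-(4-formylphenoxy)benzoate
Product: 15 methyl 4-(benzyloxy)-3-[4-(hydroxymethyl)phenoxy]benzoate
Conditions: NaBH4, MeOH/THF, 0 °C
Reagents that add atoms: none
Why: Chemoselective borohydride reduction takes the aldehyde and leaves the methyl ester.

**Step 10**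
Reactants: 15 methyl 4-(benzyloxy)-3-[4-(hydroxymethyl)phenoxy]benzoate
Product: 16 methyl 4-(benzyloxy)-3-[4-(bromomethyl)phenoxy]benzoate
Conditions: PBr3, CH2Cl2, 0 °C
Reagents that add atoms: phosphorus tribromide BrP(Br)Br
Why: Bromide displaces the activated phosphite of the benzylic alcohol at 0 °C without touching the ester or benzyl ether.

**Step 11**
Reactants: 16 methyl 4-(benzyloxy)-3-[4-(bromomethyl)phenoxy]benzoate
Product: 17 {4-[2-(benzyloxy)-5-(methoxycarbonyl)phenoxy]benzyl}triphenylphosphonium bromide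
Conditions: PPh3, toluene, reflux
Reagents that add atoms: triphenylphosphine c1ccc(cc1)P(c1ccccc1)c1ccccc1
Why: SN2 quaternisation of PPh3 by the benzylic bromide gives the Wittig salt, which precipitates from toluene.

**Step 12**
Reactants: 17 {4-[2-(benzyloxy)-5-(methoxycarbonyl)phenoxy]benzyl}triphenylphosphonium bromide; 10 6-(benzyloxy)-2-[3-(1,3-dioxolan-2-yl)phenoxy]-3-methoxybenzaldehyde
Product: 19 methyl 4-(benzyloxy)-3-[4-(2-{6-(benzyloxy)-2-[3-(1,3-dioxolan-2-yl)phenoxy]-3-methoxyphenyl}ethenyl)phenoxy]benzoate (E/Z mixture), via phosphonium ylide 18 (not isolated)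
Conditions: K2CO3, 18-crown-6 (cat.), CH2Cl2, reflux
Reagents that add atoms: none
Why: Wittig olefination with the semistabilised benzyl ylide joins the two halves under mild carbonate conditions that spare ester and acetal; the E/Z ratio is irrelevant because the alkene is reduced next.

**Step 13**
Reactants: 19 stilbene (E/Z mixture)
Product: 20 methyl 4-(benzyloxy)-3-[4-(2-{6-(benzyloxy)-2-[3-(1,3-dioxolan-2-yl)phenoxy]-3-methoxyphenyl}ethyl)phenoxy]benzoate
Conditions: H2 (1 atm), 10% Pd/C, Ph2S (cat.), EtOAc, rt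
Reagents that add atoms: none
Why: Catalytic hydrogenation over sulfide-poisoned Pd/C saturates the alkene while suppressing hydrogenolysis of the benzyl ethers and the benzylic acetal, giving one flexible bibenzyl for ring closure.

**Step 14**
Reactants: 20 bibenzyl ester
Product: 21 {4-(benzyloxy)-3-[4-(2-{6-(benzyloxy)-2-[3-(1,3-dioxolan-2-yl)phenoxy]-3-methoxyphenyl}ethyl)phenoxy]phenyl}methanol
Conditions: LiAlH4, THF, 0 °C; Fieser work-up
Reagents that add atoms: none
Why: Hydride reduction of the methyl ester gives the benzylic alcohol; acetal, benzyl ethers and diaryl ethers are inert to LiAlH4.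

**Step 15**
Reactants: 21 benzylic alcohol
Product: 23 {4-(benzyloxy)-3-[4-(2-{6-(benzyloxy)-2-(3-formylphenoxy)-3-methoxyphenyl}ethyl)phenoxy]benzyl}triphenylphosphonium bromide, via acetal phosphonium bromide 22 (not isolated)
Conditions: PPh3·HBr, MeCN, reflux; then 1 M aq. HCl, THF, rt
Reagents that add atoms: triphenylphosphine hydrobromide Br.c1ccc(cc1)P(c1ccccc1)c1ccccc1; water O
Why: The p-benzyloxybenzyl alcohol ionises easily under the mild acid and is captured by PPh3 (SN1-type phosphonium formation), and the acid/water then hydrolyses the dioxolane to release the aldehyde.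

**Step 16**
Reactants: 23 formyl phosphonium bromide
Product: 25 macrocyclic stilbene (E/Z mixture; the target skeleton with a CH=CH bridge between rings B and C and both phenols as benzyl ethers), via phosphonium ylide 24 (not isolated)
Conditions: slow addition (syringe pump, 12 h) of 23 to NaOMe, CH2Cl2/MeOH, rt, final ca. 1 mM
Reagents that add atoms: none
Why: Intramolecular Wittig macrocyclisation at high dilution closes the 18-membered ring at the unhindered B–C bridge, the flexible bibenzyl and two diaryl ether hinges letting the ylide reach the aldehyde faster than it oligomerises.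

**Step 17**
Reactants: 25 macrocyclic stilbene (E/Z mixture)
Product: 26 target macrocycle CNP0179896.0
Conditions: H2 (1–3 bar), 10% Pd/C, EtOAc/MeOH, rt
Reagents that add atoms: none
Why: Catalytic hydrogenation saturates both alkene isomers to the same bibenzyl and hydrogenolyses the two benzyl ethers, while the methyl ether and diaryl ethers survive; no stereocentre is created.

**Compound list**
1 | 3-fluoro-4-methoxyphenol | COc1ccc(O)cc1F | starting material
2 | 2-fluoro-1-methoxy-4-(methoxymethoxy)benzene | COCOc1ccc(OC)c(F)c1 | intermediate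
3 | [2-fluoro-3-methoxy-6-(methoxymethoxy)phenyl]lithium | [Li]c1c(F)c(OC)ccc1OCOC | intermediate
4 | lithium (dimethylamino)[2-fluoro-3-methoxy-6-(methoxymethoxy)phenyl]methanolate | [Li+].[O-]C(N(C)C)c1c(F)c(OC)ccc1OCOC | intermediate
5 | 2-fluoro-3-methoxy-6-(methoxymethoxy)benzaldehyde | COCOc1ccc(OC)c(F)c1C=O | intermediate
6 | 2-fluoro-6-hydroxy-3-methoxybenzaldehyde | COc1ccc(O)c(C=O)c1F | intermediate
7 | 6-(benzyloxy)-2-fluoro-3-methoxybenzaldehyde | COc1ccc(OCc2ccccc2)c(C=O)c1F | intermediate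
8 | 3-hydroxybenzaldehyde | O=Cc1cccc(O)c1 | starting material
9 | 3-(1,3-dioxolan-2-yl)phenol | Oc1cccc(c1)C1OCCO1 | intermediate
10 | 6-(benzyloxy)-2-[3-(1,3-dioxolan-2-yl)phenoxy]-3-methoxybenzaldehyde | COc1ccc(OCc2ccccc2)c(C=O)c1Oc1cccc(c1)C1OCCO1 | intermediate
11 | methyl 3,4-dihydroxybenzoate | COC(=O)c1ccc(O)c(O)c1 | starting material
12 | methyl 4-(benzyloxy)-3-hydroxybenzoate | COC(=O)c1ccc(OCc2ccccc2)c(O)c1 | intermediate
13 | 4-fluorobenzaldehyde | O=Cc1ccc(F)cc1 | starting material
14 | methyl 4-(benzyloxy)-3-(4-formylphenoxy)benzoate | COC(=O)c1ccc(OCc2ccccc2)c(Oc2ccc(C=O)cc2)c1 | intermediate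
15 | methyl 4-(benzyloxy)-3-[4-(hydroxymethyl)phenoxy]benzoate | COC(=O)c1ccc(OCc2ccccc2)c(Oc2ccc(CO)cc2)c1 | intermediate
16 | methyl 4-(benzyloxy)-3-[4-(bromomethyl)phenoxy]benzoate | COC(=O)c1ccc(OCc2ccccc2)c(Oc2ccc(CBr)cc2)c1 | intermediate
17 | {4-[2-(benzyloxy)-5-(methoxycarbonyl)phenoxy]benzyl}triphenylphosphonium bromide | [Br-].COC(=O)c1ccc(OCc2ccccc2)c(Oc2ccc(C[P+](c3ccccc3)(c3ccccc3)c3ccccc3)cc2)c1 | intermediate
18 | methyl 4-(benzyloxy)-3-{4-[(triphenylphosphoranylidene)methyl]phenoxy}benzoate (ylide) | COC(=O)c1ccc(OCc2ccccc2)c(Oc2ccc(C=P(c3ccccc3)(c3ccccc3)c3ccccc3)cc2)c1 | intermediate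
19 | methyl 4-(benzyloxy)-3-[4-(2-{6-(benzyloxy)-2-[3-(1,3-dioxolan-2-yl)phenoxy]-3-methoxyphenyl}ethenyl)phenoxy]benzoate (E/Z mixture) | COC(=O)c1ccc(OCc2ccccc2)c(Oc2ccc(C=Cc3c(OCc4ccccc4)ccc(OC)c3Oc3cccc(c3)C3OCCO3)cc2)c1 | intermediate
20 | methyl 4-(benzyloxy)-3-[4-(2-{6-(benzyloxy)-2-[3-(1,3-dioxolan-2-yl)phenoxy]-3-methoxyphenyl}ethyl)phenoxy]benzoate | COC(=O)c1ccc(OCc2ccccc2)c(Oc2ccc(CCc3c(OCc4ccccc4)ccc(OC)c3Oc3cccc(c3)C3OCCO3)cc2)c1 | intermediate
21 | {4-(benzyloxy)-3-[4-(2-{6-(benzyloxy)-2-[3-(1,3-dioxolan-2-yl)phenoxy]-3-methoxyphenyl}ethyl)phenoxy]phenyl}methanol | OCc1ccc(OCc2ccccc2)c(Oc2ccc(CCc3c(OCc4ccccc4)ccc(OC)c3Oc3cccc(c3)C3OCCO3)cc2)c1 | intermediate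
22 | {4-(benzyloxy)-3-[4-(2-{6-(benzyloxy)-2-[3-(1,3-dioxolan-2-yl)phenoxy]-3-methoxyphenyl}ethyl)phenoxy]benzyl}triphenylphosphonium bromide | [Br-].c1ccccc1[P+](c1ccccc1)(c1ccccc1)Cc1ccc(OCc2ccccc2)c(Oc2ccc(CCc3c(OCc4ccccc4)ccc(OC)c3Oc3cccc(c3)C3OCCO3)cc2)c1 | intermediate
23 | {4-(benzyloxy)-3-[4-(2-{6-(benzyloxy)-2-(3-formylphenoxy)-3-methoxyphenyl}ethyl)phenoxy]benzyl}triphenylphosphonium bromide | [Br-].c1ccccc1[P+](c1ccccc1)(c1ccccc1)Cc1ccc(OCc2ccccc2)c(Oc2ccc(CCc3c(OCc4ccccc4)ccc(OC)c3Oc3cccc(C=O)c3)cc2)c1 | intermediate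
24 | 3-{3-(benzyloxy)-2-[2-(4-{2-(benzyloxy)-5-[(triphenylphosphoranylidene)methyl]phenoxy}phenyl)ethyl]-6-methoxyphenoxy}benzaldehyde (ylide of 23) | c1ccccc1P(c1ccccc1)(c1ccccc1)=Cc1ccc(OCc2ccccc2)c(Oc2ccc(CCc3c(OCc4ccccc4)ccc(OC)c3Oc3cccc(C=O)c3)cc2)c1 | intermediate
25 | macrocyclic stilbene, E/Z mixture (18-membered ring; target skeleton with CH=CH between rings B and C, both phenols as benzyl ethers) | COc1ccc(OCc3ccccc3)c2c1Oc1cccc(c1)C=Cc1ccc(OCc3ccccc3)c(c1)Oc1ccc(cc1)CC2 | intermediate
26 | CNP0179896.0 (achiral macrocyclic bis(bibenzyl), no stereocentre) | COc1ccc(O)c2c1Oc1cccc(c1)CCc1ccc(O)c(c1)Oc1ccc(cc1)CC2 | target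

**Step count**
Total steps: 17.
Longest linear sequence: 11 steps (1 → 2 → 5 → 6 → 7 → 10 → 19 → 20 → 21 → 23 → 25 → 26; the branch from 11 through 17 is equally long). Step 5 is a one-step side branch.

**Three steps most likely to fail, with fallbacks**

Step 6 (SNAr at a fluoride flanked by CHO and OMe on an electron-rich ring). The fallback reverses the polarity of the ether formation and sets out from 7. Treating 7 with 2-(methylsulfonyl)ethanol and NaH in DMF (0 °C to rt) gives 6-(benzyloxy)-3-methoxy-2-[2-(methylsulfonyl)ethoxy]benzaldehyde F1, which eliminates methyl vinyl sulfone in the same flask to give, after acidic work-up, 6-(benzyloxy)-2-hydroxy-3-methoxybenzaldehyde F2. A copper-catalysed Ullmann ether coupling of F2 with commercial 2-(3-bromophenyl)-1,3-dioxolane (CuI, picolinic acid, K3PO4, DMSO, 90 °C) then returns to the route at 10.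

Step 13 (alkene reduction in the presence of two benzyl ethers and a benzylic acetal). The fallback gives up the selectivity and sets out from 19. Exhaustive hydrogenation (H2, Pd/C, EtOAc with a trace of Et3N) reduces the alkene and cleaves both benzyl ethers to give methyl 3-[4-(2-{2-[3-(1,3-dioxolan-2-yl)phenoxy]-6-hydroxy-3-methoxyphenyl}ethyl)phenoxy]-4-hydroxybenzoate F3. Double re-benzylation (BnBr, K2CO3, DMF, 60 °C) returns to the route at 20.

Step 16 (macrocyclisation; oligomerisation competes). The fallback closes the same bond reductively from a dialdehyde and sets out from 21. MnO2 in CH2Cl2 oxidises the benzylic alcohol to 4-(benzyloxy)-3-[4-(2-{6-(benzyloxy)-2-[3-(1,3-dioxolan-2-yl)phenoxy]-3-methoxyphenyl}ethyl)phenoxy]benzaldehyde F4. Acetal hydrolysis (1 M aq. HCl, THF, rt) gives 4-(benzyloxy)-3-[4-(2-{6-(benzyloxy)-2-(3-formylphenoxy)-3-methoxyphenyl}ethyl)phenoxy]benzaldehyde F5. An intramolecular McMurry coupling (TiCl4, Zn, pyridine, THF, reflux, slow addition at high dilution) then returns to the route at 25.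

**Further compounds**
F1 | step 6 | 6-(benzyloxy)-3-methoxy-2-[2-(methylsulfonyl)ethoxy]benzaldehyde | COc1ccc(OCc2ccccc2)c(C=O)c1OCCS(C)(=O)=O
F2 | step 6 | 6-(benzyloxy)-2-hydroxy-3-methoxybenzaldehyde | COc1ccc(OCc2ccccc2)c(C=O)c1O
F3 | step 13 | methyl 3-[4-(2-{2-[3-(1,3-dioxolan-2-yl)phenoxy]-6-hydroxy-3-methoxyphenyl}ethyl)phenoxy]-4-hydroxybenzoate | COC(=O)c1ccc(O)c(Oc2ccc(CCc3c(O)ccc(OC)c3Oc3cccc(c3)C3OCCO3)cc2)c1
F4 | step 16 | 4-(benzyloxy)-3-[4-(2-{6-(benzyloxy)-2-[3-(1,3-dioxolan-2-yl)phenoxy]-3-methoxyphenyl}ethyl)phenoxy]benzaldehyde | O=Cc1ccc(OCc2ccccc2)c(Oc2ccc(CCc3c(OCc4ccccc4)ccc(OC)c3Oc3cccc(c3)C3OCCO3)cc2)c1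
F5 | step 16 | 4-(benzyloxy)-3-[4-(2-{6-(benzyloxy)-2-(3-formylphenoxy)-3-methoxyphenyl}ethyl)phenoxy]benzaldehyde | O=Cc1ccc(OCc2ccccc2)c(Oc2ccc(CCc3c(OCc4ccccc4)ccc(OC)c3Oc3cccc(C=O)c3)cc2)c1
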